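(The constants were drawn at random within sensible limits.)

The pitfall in this flask is to read every bit of vanished free monomer as chain. The protic impurity takes free monomer one for one, and by that step alone, with the other charges as they stand, its own half-life is 1.8 s, far shorter than the run, while chains begin from the initiator that the pre-initiator releases.

free monomer 1.5 M; protic impurity 0.150 M; pre-initiator 15 mM; time 2.5 min

    monomer in chains → over-reaction product (k1 = 1.2 × 10⁻⁶ s⁻¹)
    free monomer + initiator → living end + monomer in chains (k2 = 0.0026 M⁻¹ s⁻¹)
    pre-initiator ⇌ initiator (K3 = 0.25, k3 = 0.0030 s⁻¹)
    protic impurity + free monomer → quenched substrate (k4 = 0.26 M⁻¹ s⁻¹)
    free monomer + living end → monomer in chains + living end, rate k5*[living end]*[free monomer] (k5 = 0.20 M⁻¹ s⁻¹)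

* average number of monomer units in a chain (chains begun, living or dead) at 2.5 min
* part of the free monomer that has reacted at 2.5 min

- the average divides the monomer in chains by the number of chains begun, living and dead together
- run time (flask): 2.5 min

So I count turnovers. I let the impurity take its whole charge first, and multiply the growth constant by the free monomer that remains and by the time. This gives the growth turnovers, the units that a living end present for the whole run adds: 40.5. Pre-initiator and initiator relax by their own step with a half-life of 0.770 min, shorter than the run, so I take it that chains begin neither evenly nor at a steadily rising rate, and that the average chain has grown for between a third and half of the run. With its first unit added, I expect dp between 14.5 and 21.2. One number is not enough for c: the impurity's charge gives 10.0%, and the chains add to that. With initiator held at its equilibrium level, 1.58 mM of chains begin, which gives my high estimate of c, 12.2%.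

The forecast gives dp 17 (14 to 20) and c 10.9% (10.7% to 11.2%), a narrower window on c than mine, on the grounds of “Those few chains, mostly started late with an effective growth time of about a minute”.

The simulation gives dp 17.0 and c 10.9%.

In this flask the impurity step drains free monomer with a half-life of 0.59 min at 0.0305 min, whereas the step into chains has a half-life of 69 min at 2.50 min, long against the run. At the end 0% of the protic impurity, the limiting reagent, remains. In this flask c has moved by 4 points, out of the forecast's range, at 0.0887 M or 0.211 M of protic impurity. This flask's dp, less the first unit, is 0.396 of its growth turnovers. The neighbour flask, with 0.60 M of free monomer, has 13.5 turnovers, which gives dp 6.35, and its impurity charge gives c near 25.0%; its run gives dp 6.27 and c 25.3%.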